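**Strategy.** The route rests on disconnecting the ring–chain bond C4–C1′ by an Ireland–Claisen rearrangement. The tertiary allylic alcohol C1(OH)–C2=C3–C4 of the cyclohexene ring is read as the transposed form of an allyl ester O–C2–C3=C4. The precursor is therefore the 2-propionate of a trans-1-methylcyclohex-3-ene-1,2-diol, whose two C–O centres come from one Sharpless epoxidation of nerol. One [3,3] event forms C4–C1′, relays C2 to C4 (1,4-trans to C1–O), sets C1′ through ketene acetal geometry, and leaves the alkene at C2=C3. C3′ is then set by catalyst control.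

Key step: step 6

Remark on labels: ring atoms are C1 (C–OH, methyl), C2=C3, C4 (CH bearing the chain), C5, C6; chain atoms are C1′ (CH–CH3), C2′ (CH2), C3′ (CH–OAc). The labels are kept for all intermediates. The tertiary ring hydroxyl is carried unprotected after step 6.

Step 1
Reactants: 1 nerol, (2Z)-3,7-dimethylocta-2,6-dien-1-ol
Product: 2 [(2S,3R)-3-methyl-3-(4-methylpent-3-en-1-yl)oxiran-2-yl]methanol
Conditions: Ti(OiPr)4 (cat.), L-(+)-diethyl tartrate (cat.), t-BuOOH, 4 Å MS, CH2Cl2, −20 °C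
Reagents that add atoms: tert-butyl hydroperoxide, CC(C)(C)OO
Why: Sharpless asymmetric epoxidation: the Ti–L-(+)-tartrate complex epoxidises only the allylic alkene and delivers oxygen to one face, which should set the two C–O centres (future C1 and C2) as 2S,3R in one reagent-controlled event.

Step 2
Reactants: 2 [(2S,3R)-3-methyl-3-(4-methylpent-3-en-1-yl)oxiran-2-yl]methanol
Product: 4 (2R,3S)-3-ethenyl-2-methyl-2-(4-methylpent-3-en-1-yl)oxirane, via epoxy aldehyde 3 (not isolated)
Conditions: (COCl)2, DMSO, CH2Cl2, −78 °C; Et3N; then Ph3P=CH2 (Ph3PCH3Br, n-BuLi, THF), −78 °C → rt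
Reagents that add atoms: methyltriphenylphosphonium bromide, C[P+](c1ccccc1)(c1ccccc1)c1ccccc1.[Br-]
Why: Swern oxidation followed by Wittig methylenation in the same flask avoids isolating the labile α,β-epoxy aldehyde, and neither operation touches the oxirane stereocentres.

Step 3
Reactants: 4 (2R,3S)-3-ethenyl-2-methyl-2-(4-methylpent-3-en-1-yl)oxirane
Product: 5 (1S,6R)-6-methyl-7-oxabicyclo[4.1.0]hept-2-ene
Conditions: Grubbs II (3 mol%), CH2Cl2 (0.02 M), 40 °C; volatile product kept in solution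
Reagents that add atoms: none
Why: Ring-closing metathesis: the cis arrangement of the vinyl and homoprenyl arms on the nerol-derived oxirane allows six-membered ring closure with loss of isobutene, and no stereocentre is involved.

Step 4
Reactants: 5 (1S,6R)-6-methyl-7-oxabicyclo[4.1.0]hept-2-ene
Product: 6 (1R,6R)-6-hydroxy-6-methylcyclohex-2-en-1-yl propanoate
Conditions: EtCO2Cs (2 equiv), EtCO2H (1 equiv), DMF, 50 °C
Reagents that add atoms: propanoic acid, CCC(=O)O
Why: SN2 opening of a vinyl epoxide by carboxylate: under basic, non-ionising conditions the nucleophile should attack the allylic secondary carbon C2 (trans-diaxial opening, tertiary C1 closed to SN2) with inversion, which turns the cis epoxide into the trans diol monoester with the acyl group on C2.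

Step 5
Reactants: 6 (1R,6R)-6-hydroxy-6-methylcyclohex-2-en-1-yl propanoate
Product: 7 (1R,6R)-6-methyl-6-[(trimethylsilyl)oxy]cyclohex-2-en-1-yl propanoate
Conditions: TMSOTf, 2,6-lutidine, CH2Cl2, −78 °C
Reagents that add atoms: trimethylsilyl trifluoromethanesulfonate, C[Si](C)(C)OS(=O)(=O)C(F)(F)F
Why: Silyl triflate silylation is the standard protection of a hindered tertiary alcohol, tolerates the ester, and removes the alkoxide that could otherwise cause acyl migration during enolisation.

Step 6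
Reactants: 7 (1R,6R)-6-methyl-6-[(trimethylsilyl)oxy]cyclohex-2-en-1-yl propanoate
Product: 10 (2S)-2-[(1R,4R)-4-hydroxy-4-methylcyclohex-2-en-1-yl]propanoic acid, via silyl ketene acetal 8 (not isolated), via silyl ester 9 (not isolated)
Conditions: LDA, THF/DMPU (3:1), −78 °C; TMSCl, −78 °C → 50 °C; then MeOH, citric acid (cat.), rt
Reagents that add atoms: none
Why: Ireland–Claisen rearrangement: kinetic deprotonation in THF/DMPU gives the Z(O)-lithium enolate, which is O-silylated to the (Z)-silyl ketene acetal 8 and then undergoes a concerted suprafacial [3,3] shift across O–C2–C3=C4, breaking C2–O and making C4–C1′ to give silyl ester 9, and methanolysis frees acid 10. The closest known reaction type is the ester-enolate Claisen rearrangement of cyclohex-2-enyl propionates; no ring is closed, and the six-membered transition state is expected to be boat-like. C4 is set by 1,3-chirality transfer: the new bond must form on the ring face that carried the pseudoaxial C2–O bond, anti to the C1 silyloxy group, which gives the 1,4-trans relation of C1–O and C4–C1′ and leaves the alkene at C2=C3. C1′ is set by ketene acetal geometry together with the boat preference of cyclohexenyl systems: the chair would place the OSiMe3-bearing carbon over the ring against the axial C6–H, whereas the boat turns it outward and, with the Z acetal, puts only H over C5 and the methyl group outside. The selectivity needed is boat over chair with a geometrically pure Z acetal, which DMPU should secure; any E acetal reacting through the chair leads to the same diastereomer, so only E/boat or Z/chair leakage would erode the result. C1 is not touched.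

Step 7
Reactants: 10 (2S)-2-[(1R,4R)-4-hydroxy-4-methylcyclohex-2-en-1-yl]propanoic acid
Product: 11 (1R,4R)-4-[(2S)-1-hydroxypropan-2-yl]-1-methylcyclohex-2-en-1-ol
Conditions: LiAlH4, THF, 0 °C → rt; Rochelle salt work-up
Reagents that add atoms: none
Why: Hydride reduction of the carboxylic acid to the primary alcohol proceeds through the carboxylate, so C1′ is not enolised, and the isolated alkene and tertiary alcohol are inert.

Step 8
Reactants: 11 (1R,4R)-4-[(2S)-1-hydroxypropan-2-yl]-1-methylcyclohex-2-en-1-ol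
Product: 12 (1R,4R)-4-[(2S)-1-iodopropan-2-yl]-1-methylcyclohex-2-en-1-ol
Conditions: I2, PPh3, imidazole, CH2Cl2, 0 °C
Reagents that add atoms: iodine, II
Why: Appel-type iodination (PPh3/I2/imidazole) should be selective for the primary hydroxyl over the hindered tertiary one at 0 °C.

Step 9
Reactants: 12 (1R,4R)-4-[(2S)-1-iodopropan-2-yl]-1-methylcyclohex-2-en-1-ol
Product: 13 (4R)-4-[(1S,4R)-4-hydroxy-4-methylcyclohex-2-en-1-yl]pentanenitrile
Conditions: MeCN, n-BuLi (3 equiv), THF, −78 °C; then 12, DMPU, −78 °C → rt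
Reagents that add atoms: acetonitrile, CC#N
Why: SN2 alkylation of lithioacetonitrile, a small carbanion that substitutes β-branched primary iodides, with the excess reagent first converting the tertiary hydroxyl into its inert alkoxide.

Step 10
Reactants: 13 (4R)-4-[(1S,4R)-4-hydroxy-4-methylcyclohex-2-en-1-yl]pentanenitrile
Product: 14 (4R)-4-[(1S,4R)-4-hydroxy-4-methylcyclohex-2-en-1-yl]pentanal
Conditions: DIBAL-H (2.5 equiv), CH2Cl2, −78 °C; aq. Rochelle salt, pH 5 buffer
Reagents that add atoms: water, O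
Why: Partial reduction of a nitrile by DIBAL-H stops at the N-aluminoimine, which hydrolyses to the aldehyde on mild aqueous work-up.

Step 11
Reactants: 15 methyl (triphenyl-λ5-phosphanylidene)acetate; 16 5-bromo-2-methylpent-2-ene
Product: 18 methyl 6-methyl-2-(triphenyl-λ5-phosphanylidene)hept-5-enoate, via phosphonium bromide 17 (not isolated)
Conditions: NaI (cat.), MeCN, reflux; then 2 M NaOH, CH2Cl2, 0 °C
Reagents that add atoms: none
Why: C-Alkylation of a stabilised phosphorus ylide by a primary halide gives the α-substituted phosphonium salt, and deprotonation returns the α-alkylated stabilised ylide.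

Step 12
Reactants: 14 (4R)-4-[(1S,4R)-4-hydroxy-4-methylcyclohex-2-en-1-yl]pentanal; 18 methyl 6-methyl-2-(triphenyl-λ5-phosphanylidene)hept-5-enoate
Product: 20 methyl (2E,4S,6R)-6-[(1S,4R)-4-hydroxy-4-methylcyclohex-2-en-1-yl]-2-(4-methylpent-3-en-1-yl)-4-[(phenylamino)oxy]hept-2-enoate, via aminoxy aldehyde 19 (not isolated)
Conditions: D-proline (20 mol%), PhNO, DMSO, rt; then 18, 0 °C → rt
Reagents that add atoms: nitrosobenzene, O=Nc1ccccc1
Why: Proline-catalysed α-aminoxylation (O-nitroso aldol) through the enamine, in which the carboxylic acid of D-proline directs PhN=O to one enamine face and should set C3′ as S under catalyst control, followed by Wittig olefination in the same flask with the α-branched stabilised ylide, which should give the E trisubstituted enoate.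

Step 13
Reactants: 20 methyl (2E,4S,6R)-6-[(1S,4R)-4-hydroxy-4-methylcyclohex-2-en-1-yl]-2-(4-methylpent-3-en-1-yl)-4-[(phenylamino)oxy]hept-2-enoate
Product: 21 methyl (2E,4S,6R)-4-hydroxy-6-[(1S,4R)-4-hydroxy-4-methylcyclohex-2-en-1-yl]-2-(4-methylpent-3-en-1-yl)hept-2-enoate
Conditions: Zn dust, AcOH/THF, 0 °C → rt
Reagents that add atoms: none
Why: Reductive N–O bond cleavage by zinc in acetic acid frees the allylic alcohol without breaking the C3′–O bond and should leave the enoate and the alkenes untouched.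

Step 14
Reactants: 21 methyl (2E,4S,6R)-4-hydroxy-6-[(1S,4R)-4-hydroxy-4-methylcyclohex-2-en-1-yl]-2-(4-methylpent-3-en-1-yl)hept-2-enoate
Product: 22 methyl (2E,4S,6R)-4-acetoxy-6-[(1S,4R)-4-hydroxy-4-methylcyclohex-2-en-1-yl]-2-(4-methylpent-3-en-1-yl)hept-2-enoate (CNP0360342.1)
Conditions: Ac2O (1.3 equiv), pyridine, DMAP (cat.), CH2Cl2, 0 °C
Reagents that add atoms: acetic anhydride, CC(=O)OC(C)=O
Why: Acylation under nucleophilic catalysis should be selective for the secondary allylic hydroxyl, because the tertiary ring alcohol is too hindered to react at 0 °C.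

**Compound list**

1 | nerol, (2Z)-3,7-dimethylocta-2,6-dien-1-ol | CC(C)=CCC/C(C)=C\CO | starting material
2 | [(2S,3R)-3-methyl-3-(4-methylpent-3-en-1-yl)oxiran-2-yl]methanol | C[C@]1(CCC=C(C)C)O[C@H]1CO | intermediate
3 | (2R,3R)-3-methyl-3-(4-methylpent-3-en-1-yl)oxirane-2-carbaldehyde | C[C@]1(CCC=C(C)C)O[C@H]1C=O | intermediate (not isolated)
4 | (2R,3S)-3-ethenyl-2-methyl-2-(4-methylpent-3-en-1-yl)oxirane | C[C@]1(CCC=C(C)C)O[C@H]1C=C | intermediate
5 | (1S,6R)-6-methyl-7-oxabicyclo[4.1.0]hept-2-ene | C[C@@]12CCC=C[C@@H]1O2 | intermediate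
6 | (1R,6R)-6-hydroxy-6-methylcyclohex-2-en-1-yl propanoate | CCC(=O)O[C@@H]1C=CCC[C@@]1(C)O | intermediate
7 | (1R,6R)-6-methyl-6-[(trimethylsilyl)oxy]cyclohex-2-en-1-yl propanoate | CCC(=O)O[C@@H]1C=CCC[C@@]1(C)O[Si](C)(C)C | intermediate
8 | trimethyl{[(1Z)-1-{[(1R,6R)-6-methyl-6-(trimethylsilyloxy)cyclohex-2-en-1-yl]oxy}prop-1-en-1-yl]oxy}silane | C/C=C(\O[Si](C)(C)C)O[C@@H]1C=CCC[C@@]1(C)O[Si](C)(C)C | intermediate (not isolated)
9 | trimethylsilyl (2S)-2-[(1R,4R)-4-methyl-4-(trimethylsilyloxy)cyclohex-2-en-1-yl]propanoate | C[Si](C)(C)OC(=O)[C@@H](C)[C@H]1C=C[C@](C)(O[Si](C)(C)C)CC1 | intermediate (not isolated)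
10 | (2S)-2-[(1R,4R)-4-hydroxy-4-methylcyclohex-2-en-1-yl]propanoic acid | OC(=O)[C@@H](C)[C@H]1C=C[C@](C)(O)CC1 | intermediate
11 | (1R,4R)-4-[(2S)-1-hydroxypropan-2-yl]-1-methylcyclohex-2-en-1-ol | OC[C@@H](C)[C@H]1C=C[C@](C)(O)CC1 | intermediate
12 | (1R,4R)-4-[(2S)-1-iodopropan-2-yl]-1-methylcyclohex-2-en-1-ol | IC[C@@H](C)[C@H]1C=C[C@](C)(O)CC1 | intermediate
13 | (4R)-4-[(1S,4R)-4-hydroxy-4-methylcyclohex-2-en-1-yl]pentanenitrile | N#CCC[C@@H](C)[C@H]1C=C[C@](C)(O)CC1 | intermediate
14 | (4R)-4-[(1S,4R)-4-hydroxy-4-methylcyclohex-2-en-1-yl]pentanal | O=CCC[C@@H](C)[C@H]1C=C[C@](C)(O)CC1 | intermediate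
15 | methyl (triphenyl-λ5-phosphanylidene)acetate | COC(=O)C=P(c1ccccc1)(c1ccccc1)c1ccccc1 | starting material
16 | 5-bromo-2-methylpent-2-ene | CC(C)=CCCBr | starting material
17 | (1-methoxy-6-methyl-1-oxohept-5-en-2-yl)triphenylphosphonium bromide | COC(=O)C(CCC=C(C)C)[P+](c1ccccc1)(c1ccccc1)c1ccccc1.[Br-] | intermediate (not isolated)
18 | methyl 6-methyl-2-(triphenyl-λ5-phosphanylidene)hept-5-enoate | COC(=O)C(CCC=C(C)C)=P(c1ccccc1)(c1ccccc1)c1ccccc1 | intermediate
19 | (2S,4R)-4-[(1S,4R)-4-hydroxy-4-methylcyclohex-2-en-1-yl]-2-[(phenylamino)oxy]pentanal | O=C[C@H](C[C@@H](C)[C@H]1C=C[C@](C)(O)CC1)ONc1ccccc1 | intermediate (not isolated)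
20 | methyl (2E,4S,6R)-6-[(1S,4R)-4-hydroxy-4-methylcyclohex-2-en-1-yl]-2-(4-methylpent-3-en-1-yl)-4-[(phenylamino)oxy]hept-2-enoate | COC(=O)/C(=C/[C@H](C[C@@H](C)[C@H]1C=C[C@](C)(O)CC1)ONc1ccccc1)CCC=C(C)C | intermediate
21 | methyl (2E,4S,6R)-4-hydroxy-6-[(1S,4R)-4-hydroxy-4-methylcyclohex-2-en-1-yl]-2-(4-methylpent-3-en-1-yl)hept-2-enoate | COC(=O)/C(=C/[C@H](C[C@@H](C)[C@H]1C=C[C@](C)(O)CC1)O)CCC=C(C)C | intermediate
22 | methyl (2E,4S,6R)-4-acetoxy-6-[(1S,4R)-4-hydroxy-4-methylcyclohex-2-en-1-yl]-2-(4-methylpent-3-en-1-yl)hept-2-enoate | COC(=O)/C(=C/[C@H](C[C@@H](C)[C@H]1C=C[C@](C)(O)CC1)OC(C)=O)CCC=C(C)C | target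

**Step count.** Total: 14 steps. Longest linear sequence: 13 steps (1 → 22 through steps 1–10 and 12–14); step 11 is a one-step side branch.

**Steps most likely to fail**

Step 6. Discrimination between the boat and chair transition states, or control of ketene acetal geometry, may be insufficient, which would give a mixture of C1′ epimers. The fallback keeps the [3,3] shift for C4 but sets C1′ with an auxiliary. It sets out from 5. Opening with CsOAc/AcOH in DMF gives (1R,6R)-6-hydroxy-6-methylcyclohex-2-en-1-yl acetate F1, and TESOTf/2,6-lutidine gives (1R,6R)-6-methyl-6-[(triethylsilyl)oxy]cyclohex-2-en-1-yl acetate F2. Ireland–Claisen rearrangement of the acetate (LDA, TMSCl, THF, −78 °C → rt, aqueous NH4Cl work-up) creates only C4 and gives 2-[(1S,4R)-4-methyl-4-(triethylsilyloxy)cyclohex-2-en-1-yl]acetic acid F3. Acylation of (S)-4-benzyl-1,3-oxazolidin-2-one (PivCl, Et3N, LiCl, THF) gives (4S)-4-benzyl-3-{2-[(1S,4R)-4-methyl-4-(triethylsilyloxy)cyclohex-2-en-1-yl]acetyl}-1,3-oxazolidin-2-one F4. Evans methylation (NaHMDS, MeI, THF, −78 °C), in which the benzyl group shields one face of the chelated Z enolate, gives (4S)-4-benzyl-3-{(2S)-2-[(1R,4R)-4-methyl-4-(triethylsilyloxy)cyclohex-2-en-1-yl]propanoyl}-1,3-oxazolidin-2-one F5. LiBH4 reduction gives (2S)-2-[(1R,4R)-4-methyl-4-(triethylsilyloxy)cyclohex-2-en-1-yl]propan-1-ol F6, and TBAF in THF comes back to the route at 11.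

Step 4. The carboxylate is a weak nucleophile, so SN2′ (1,4-) opening, attack at the tertiary carbon through an ionising pathway (which would also erode enantiopurity), or rearrangement of the vinyl epoxide may compete. The fallback separates C–O bond formation from acylation. It sets out from 5: hydrolysis with KOH in DMSO/H2O at 80 °C (a small, hard nucleophile under strictly basic conditions) gives (1R,2R)-1-methylcyclohex-3-ene-1,2-diol F7. Selective acylation of the secondary hydroxyl with propanoic anhydride (1.1 equiv), pyridine and catalytic DMAP at 0 °C comes back to the route at 6.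

Step 12. Olefination of the labile α-aminoxy aldehyde by the hindered α-branched ylide may be slow, which would allow epimerisation at C3′ or elimination before the Wittig reaction is complete. The fallback isolates a stable alcohol and olefinates a robust α-silyloxy aldehyde. It sets out from 14. D-Proline/PhNO in DMSO followed by NaBH4 in the same flask gives (2S,4R)-4-[(1S,4R)-4-hydroxy-4-methylcyclohex-2-en-1-yl]-2-[(phenylamino)oxy]pentan-1-ol F8, and Zn/AcOH gives (2S,4R)-4-[(1S,4R)-4-hydroxy-4-methylcyclohex-2-en-1-yl]pentane-1,2-diol F9. TESCl (2.2 equiv) and imidazole in DMF at 0 °C silylate the primary and secondary hydroxyls to give (1R,4S)-4-[(2R,4S)-4,5-bis(triethylsilyloxy)pentan-2-yl]-1-methylcyclohex-2-en-1-ol F10. Swern conditions (−78 → −30 °C) selectively cleave and oxidise the primary silyl ether to give (2S,4R)-4-[(1S,4R)-4-hydroxy-4-methylcyclohex-2-en-1-yl]-2-[(triethylsilyl)oxy]pentanal F11. Wittig reaction with 18 in CH2Cl2 gives methyl (2E,4S,6R)-6-[(1S,4R)-4-hydroxy-4-methylcyclohex-2-en-1-yl]-2-(4-methylpent-3-en-1-yl)-4-[(triethylsilyl)oxy]hept-2-enoate F12, and HF·pyridine in THF/pyridine comes back to the route at 21.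

**Further compounds**

F1 | step 6 | (1R,6R)-6-hydroxy-6-methylcyclohex-2-en-1-yl acetate | CC(=O)O[C@@H]1C=CCC[C@@]1(C)O
F2 | step 6 | (1R,6R)-6-methyl-6-[(triethylsilyl)oxy]cyclohex-2-en-1-yl acetate | CC(=O)O[C@@H]1C=CCC[C@@]1(C)O[Si](CC)(CC)CC
F3 | step 6 | 2-[(1S,4R)-4-methyl-4-(triethylsilyloxy)cyclohex-2-en-1-yl]acetic acid | OC(=O)C[C@H]1C=C[C@](C)(O[Si](CC)(CC)CC)CC1
F4 | step 6 | (4S)-4-benzyl-3-{2-[(1S,4R)-4-methyl-4-(triethylsilyloxy)cyclohex-2-en-1-yl]acetyl}-1,3-oxazolidin-2-one | O=C(C[C@H]1C=C[C@](C)(O[Si](CC)(CC)CC)CC1)N1[C@@H](Cc2ccccc2)COC1=O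
F5 | step 6 | (4S)-4-benzyl-3-{(2S)-2-[(1R,4R)-4-methyl-4-(triethylsilyloxy)cyclohex-2-en-1-yl]propanoyl}-1,3-oxazolidin-2-one | O=C([C@@H](C)[C@H]1C=C[C@](C)(O[Si](CC)(CC)CC)CC1)N1[C@@H](Cc2ccccc2)COC1=O
F6 | step 6 | (2S)-2-[(1R,4R)-4-methyl-4-(triethylsilyloxy)cyclohex-2-en-1-yl]propan-1-ol | OC[C@@H](C)[C@H]1C=C[C@](C)(O[Si](CC)(CC)CC)CC1
F7 | step 4 | (1R,2R)-1-methylcyclohex-3-ene-1,2-diol | O[C@@H]1C=CCC[C@@]1(C)O
F8 | step 12 | (2S,4R)-4-[(1S,4R)-4-hydroxy-4-methylcyclohex-2-en-1-yl]-2-[(phenylamino)oxy]pentan-1-ol | OC[C@H](C[C@@H](C)[C@H]1C=C[C@](C)(O)CC1)ONc1ccccc1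
F9 | step 12 | (2S,4R)-4-[(1S,4R)-4-hydroxy-4-methylcyclohex-2-en-1-yl]pentane-1,2-diol | OC[C@H](C[C@@H](C)[C@H]1C=C[C@](C)(O)CC1)O
F10 | step 12 | (1R,4S)-4-[(2R,4S)-4,5-bis(triethylsilyloxy)pentan-2-yl]-1-methylcyclohex-2-en-1-ol | CC[Si](CC)(CC)OC[C@H](C[C@@H](C)[C@H]1C=C[C@](C)(O)CC1)O[Si](CC)(CC)CC
F11 | step 12 | (2S,4R)-4-[(1S,4R)-4-hydroxy-4-methylcyclohex-2-en-1-yl]-2-[(triethylsilyl)oxy]pentanal | O=C[C@H](C[C@@H](C)[C@H]1C=C[C@](C)(O)CC1)O[Si](CC)(CC)CC
F12 | step 12 | methyl (2E,4S,6R)-6-[(1S,4R)-4-hydroxy-4-methylcyclohex-2-en-1-yl]-2-(4-methylpent-3-en-1-yl)-4-[(triethylsilyl)oxy]hept-2-enoate | COC(=O)/C(=C/[C@H](C[C@@H](C)[C@H]1C=C[C@](C)(O)CC1)O[Si](CC)(CC)CC)CCC=C(C)C
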